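**Plan**

- Retrosynthesis: the two aryl O–Si bonds are cut first. The C9 methyl on C8 (the CH next to the CH2 of guaiacyl ring A) is then traced back through CH2–B to a boron atom on C8. The central C8–C8' bond is cut last, and the ring B half is cut once more at C7'–C8'.
- Enabling feature: C8 and C8' are both secondary sp3 carbons carrying H, CH3 and an ArCH2 group. One methyl can therefore stand in for boron: C8 becomes a carbenoid carbon (Li plus a benzoate leaving group, from the CH2–O carbon of homovanillyl alcohol), and C8' becomes the migrating carbon of a secondary boronic ester attached to syringyl ring B.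
- Forward: the ring A half (2 steps) and the ring B half (3 steps) are made separately and joined by lithiation–borylation. Matteson CH2 insertion, protodeboronation and desilylation then finish the chain.
- Stereochemistry: C8' comes from (−)-sparteine-mediated lithiation in step 5, C8 from (+)-sparteine-mediated lithiation in step 6. Both are transferred stereospecifically (retention at boron capture and at the migrating carbon, inversion at the carbenoid carbon).
- Each center is thus set by its own reagent, independent of the near-symmetry of the molecule, which differs only by one remote OMe on ring B.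

Key step: step 6

Assumption: (−)-sparteine/s-BuLi removes the pro-S proton α to oxygen of a primary alkyl 2,4,6-triisopropylbenzoate and (+)-sparteine the pro-R proton, as is general for this ester class; compounds 4 and 9, both sparteine enantiomers and ClCH2Bpin are taken as purchasable.

Abbreviations: TIB = 2,4,6-triisopropylbenzoyl; TIPS = triisopropylsilyl; Bpin = 4,4,5,5-tetramethyl-1,3,2-dioxaborolan-2-yl.

**Route**

Step 1
Reactants: 1 homovanillyl alcohol [4-(2-hydroxyethyl)-2-methoxyphenol]
Product: 2 2-(4-hydroxy-3-methoxyphenyl)ethyl 2,4,6-triisopropylbenzoate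
Conditions: TIBOH, PPh3, DIAD, THF, 0 °C to rt
Reagents that add atoms: 2,4,6-triisopropylbenzoic acid, CC(C)c1cc(C(C)C)c(C(=O)O)c(C(C)C)c1
Why: Mitsunobu esterification, in which the carboxylic acid (far more acidic than the phenol) protonates the betaine and its carboxylate displaces the primary alkoxyphosphonium group, so the aliphatic hydroxyl should be acylated while the phenol stays free; no stereocenter is formed.

Step 2
Reactants: 2 2-(4-hydroxy-3-methoxyphenyl)ethyl 2,4,6-triisopropylbenzoate
Product: 3 2-[3-methoxy-4-(triisopropylsilyloxy)phenyl]ethyl 2,4,6-triisopropylbenzoate (fragment A)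
Conditions: TIPSCl, imidazole, DMF, rt
Reagents that add atoms: triisopropylsilyl chloride, CC(C)[Si](Cl)(C(C)C)C(C)C
Why: Imidazole-promoted silylation (silyl ether formation) masks the acidic phenol as a bulky TIPS ether that should withstand s-BuLi at −78 °C and offers no benzylic or strongly ortho-directing site.

Step 3
Reactants: 4 4-bromo-2,6-dimethoxyphenol
Product: 5 (4-bromo-2,6-dimethoxyphenoxy)triisopropylsilane
Conditions: TIPSCl, imidazole, DMAP (cat.), DMF, 40 °C
Reagents that add atoms: triisopropylsilyl chloride, CC(C)[Si](Cl)(C(C)C)C(C)C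
Why: Silyl ether formation of the hindered phenol flanked by two methoxy groups, driven by the nucleophilic catalyst and mild warming, gives a protecting group compatible with the organolithium steps that follow.

Step 4
Reactants: 5 (4-bromo-2,6-dimethoxyphenoxy)triisopropylsilane
Product: 8 2-{[3,5-dimethoxy-4-(triisopropylsilyloxy)phenyl]methyl}-4,4,5,5-tetramethyl-1,3,2-dioxaborolane, via aryllithium 6 (not isolated), via chloromethyl boronate complex 7 (not isolated)
Conditions: n-BuLi, THF, −78 °C; ClCH2Bpin, −78 °C to rt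
Reagents that add atoms: 2-(chloromethyl)-4,4,5,5-tetramethyl-1,3,2-dioxaborolane, ClCB1OC(C)(C)C(C)(C)O1
Why: Bromine–lithium exchange followed by Matteson-type alkylation of a (halomethyl)boronic ester, in which aryllithium 6 adds to boron and the aryl group of boronate 7 shifts from boron to carbon with loss of chloride on warming, should give the benzylic boronic ester.

Step 5
Reactants: 9 ethyl 2,4,6-triisopropylbenzoate; 8 2-{[3,5-dimethoxy-4-(triisopropylsilyloxy)phenyl]methyl}-4,4,5,5-tetramethyl-1,3,2-dioxaborolane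
Product: 12 2-{(2R)-1-[3,5-dimethoxy-4-(triisopropylsilyloxy)phenyl]propan-2-yl}-4,4,5,5-tetramethyl-1,3,2-dioxaborolane (fragment B), via lithiated ethyl ester 10 (not isolated), via boronate complex 11 (not isolated)
Conditions: 9, s-BuLi, (−)-sparteine, Et2O, −78 °C; then 8, −78 °C; then 35 °C
Reagents that add atoms: none
Why: Lithiation–borylation (sparteine-mediated asymmetric deprotonation, then stereospecific 1,2-metallate rearrangement), in which s-BuLi/(−)-sparteine removes the pro-S proton of 9 to give configurationally stable 10, boron is captured with retention, and the benzyl group of 11 migrates anti to the departing benzoate with inversion, so the new stereocenter (the future C8') should be R under reagent control.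

Step 6
Reactants: 3 2-[3-methoxy-4-(triisopropylsilyloxy)phenyl]ethyl 2,4,6-triisopropylbenzoate (fragment A); 12 2-{(2R)-1-[3,5-dimethoxy-4-(triisopropylsilyloxy)phenyl]propan-2-yl}-4,4,5,5-tetramethyl-1,3,2-dioxaborolane (fragment B)
Product: 15 2-{(2S,3R)-1-[3-methoxy-4-(triisopropylsilyloxy)phenyl]-4-[3,5-dimethoxy-4-(triisopropylsilyloxy)phenyl]-3-methylbutan-2-yl}-4,4,5,5-tetramethyl-1,3,2-dioxaborolane, via lithiated ester 13 (not isolated), via boronate complex 14 (not isolated)
Conditions: 3, s-BuLi, (+)-sparteine, Et2O, −78 °C; then 12, −78 °C; then 35 °C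
Reagents that add atoms: none
Why: s-BuLi/(+)-sparteine, held by the ester carbonyl, removes the pro-R proton α to oxygen of 3 to give the configurationally stable carbenoid 13, which adds to the boron of 12 with retention to give boronate 14; on warming the secondary alkyl group shifts from boron to carbon anti-periplanar to the departing triisopropylbenzoate, which forms the C8–C8' bond. The closest known reaction type is the lithiation–borylation homologation of secondary alkyl pinacol boronic esters with sparteine-derived lithiated primary alkyl triisopropylbenzoates. No ring is closed. The new stereocenter C8 is set by the reagent alone: the R configuration of 13 passes through retention at boron capture and inversion in the 1,2-shift to give 8S, while C8' is not new and keeps its R configuration because a migrating carbon retains configuration. The step needs lithiation α to oxygen instead of at the benzylic CH2 or on ring A, which carbonyl-directed deprotonation, the bulk of the benzoate and the electron-rich silyl-protected ring A should secure, and it needs carbon migration instead of oxygen migration, which the good benzoate leaving group and the anti-periplanar C–B bond secure. Because each center is fixed independently, the pseudo-meso relationship and the absolute sense do not depend on the remote difference between rings A and B, and the minor enantiomers of both partners should end up mainly in a separable diastereomer.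

Step 7
Reactants: 15 2-{(2S,3R)-1-[3-methoxy-4-(triisopropylsilyloxy)phenyl]-4-[3,5-dimethoxy-4-(triisopropylsilyloxy)phenyl]-3-methylbutan-2-yl}-4,4,5,5-tetramethyl-1,3,2-dioxaborolane
Product: 17 2-{(2S,3R)-4-[3,5-dimethoxy-4-(triisopropylsilyloxy)phenyl]-2-{[3-methoxy-4-(triisopropylsilyloxy)phenyl]methyl}-3-methylbutyl}-4,4,5,5-tetramethyl-1,3,2-dioxaborolane, via chloromethyl boronate complex 16 (not isolated)
Conditions: BrCH2Cl, n-BuLi, THF, −78 °C to rt
Reagents that add atoms: bromochloromethane, ClCBr
Why: Matteson homologation, in which chloromethyllithium formed in the flask adds to boron at −78 °C to give boronate 16 and, on warming after the excess carbenoid has decayed, the secondary alkyl group shifts to carbon with loss of chloride and retention at C8, so a single CH2 should be inserted.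

Step 8
Reactants: 17 2-{(2S,3R)-4-[3,5-dimethoxy-4-(triisopropylsilyloxy)phenyl]-2-{[3-methoxy-4-(triisopropylsilyloxy)phenyl]methyl}-3-methylbutyl}-4,4,5,5-tetramethyl-1,3,2-dioxaborolane
Product: 20 triisopropyl{4-[(2S,3R)-4-(3,5-dimethoxy-4-triisopropylsilyloxyphenyl)-2,3-dimethylbutyl]-2-methoxyphenoxy}silane (bis-TIPS ether of the target), via phenyl boronate complex 18 (not isolated), via primary alkyl radical 19 (not isolated)
Conditions: PhLi, THF, 0 °C; solvent exchange; Ir[dF(CF3)ppy]2(dtbbpy)PF6 (cat.), PhSH, MeOH/acetone, blue LEDs, rt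
Reagents that add atoms: none
Why: Photoredox protodeboronation of a primary alkyl pinacol boronic ester, in which single-electron oxidation of the electron-rich boronate 18 by the excited photocatalyst cleaves the C–B bond to radical 19 and thiophenol supplies the hydrogen atom, should turn the boron placeholder into the C9 methyl group without touching the adjacent stereocenter.

Step 9
Reactants: 20 triisopropyl{4-[(2S,3R)-4-(3,5-dimethoxy-4-triisopropylsilyloxyphenyl)-2,3-dimethylbutyl]-2-methoxyphenoxy}silane
Product: 21 4-[(2R,3S)-4-(4-hydroxy-3-methoxyphenyl)-2,3-dimethylbutyl]-2,6-dimethoxyphenol (target)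
Conditions: Bu4NF, THF, 0 °C to rt; aq. NH4Cl
Reagents that add atoms: none
Why: Fluoride-mediated desilylation, driven by the strong Si–F bond and the good phenoxide leaving groups, should free both phenols while leaving the methyl ethers and both stereocenters untouched.

**Compound list**

1 | homovanillyl alcohol, 4-(2-hydroxyethyl)-2-methoxyphenol | COc1cc(CCO)ccc1O | starting material
2 | 2-(4-hydroxy-3-methoxyphenyl)ethyl 2,4,6-triisopropylbenzoate | COc1cc(CCOC(=O)c2c(C(C)C)cc(C(C)C)cc2C(C)C)ccc1O | intermediate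
3 | 2-[3-methoxy-4-(triisopropylsilyloxy)phenyl]ethyl 2,4,6-triisopropylbenzoate (fragment A) | COc1cc(CCOC(=O)c2c(C(C)C)cc(C(C)C)cc2C(C)C)ccc1O[Si](C(C)C)(C(C)C)C(C)C | intermediate
4 | 4-bromo-2,6-dimethoxyphenol | COc1cc(Br)cc(OC)c1O | starting material
5 | (4-bromo-2,6-dimethoxyphenoxy)triisopropylsilane | COc1cc(Br)cc(OC)c1O[Si](C(C)C)(C(C)C)C(C)C | intermediate
6 | [3,5-dimethoxy-4-(triisopropylsilyloxy)phenyl]lithium | COc1cc([Li])cc(OC)c1O[Si](C(C)C)(C(C)C)C(C)C | intermediate
7 | lithium (chloromethyl)[3,5-dimethoxy-4-(triisopropylsilyloxy)phenyl](pinacolato)borate | [Li+].COc1cc([B-]2(CCl)OC(C)(C)C(C)(C)O2)cc(OC)c1O[Si](C(C)C)(C(C)C)C(C)C | intermediate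
8 | 2-{[3,5-dimethoxy-4-(triisopropylsilyloxy)phenyl]methyl}-4,4,5,5-tetramethyl-1,3,2-dioxaborolane | COc1cc(CB2OC(C)(C)C(C)(C)O2)cc(OC)c1O[Si](C(C)C)(C(C)C)C(C)C | intermediate
9 | ethyl 2,4,6-triisopropylbenzoate | CCOC(=O)c1c(C(C)C)cc(C(C)C)cc1C(C)C | starting material
10 | (S)-1-lithioethyl 2,4,6-triisopropylbenzoate (sparteine-bound) | C[C@H]([Li])OC(=O)c1c(C(C)C)cc(C(C)C)cc1C(C)C | intermediate
11 | lithium boronate from 10 and 8, (S) at the O-bearing carbon | [Li+].C[C@@H](OC(=O)c1c(C(C)C)cc(C(C)C)cc1C(C)C)[B-]2(Cc3cc(OC)c(O[Si](C(C)C)(C(C)C)C(C)C)c(OC)c3)OC(C)(C)C(C)(C)O2 | intermediate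
12 | 2-{(2R)-1-[3,5-dimethoxy-4-(triisopropylsilyloxy)phenyl]propan-2-yl}-4,4,5,5-tetramethyl-1,3,2-dioxaborolane (fragment B) | C[C@H](Cc1cc(OC)c(O[Si](C(C)C)(C(C)C)C(C)C)c(OC)c1)B2OC(C)(C)C(C)(C)O2 | intermediate
13 | (R)-1-lithio-2-[3-methoxy-4-(triisopropylsilyloxy)phenyl]ethyl 2,4,6-triisopropylbenzoate (sparteine-bound) | COc1cc(C[C@@H]([Li])OC(=O)c2c(C(C)C)cc(C(C)C)cc2C(C)C)ccc1O[Si](C(C)C)(C(C)C)C(C)C | intermediate
14 | lithium boronate from 13 and 12 | [Li+].COc1cc(C[C@H](OC(=O)c2c(C(C)C)cc(C(C)C)cc2C(C)C)[B-]3(OC(C)(C)C(C)(C)O3)[C@H](C)Cc2cc(OC)c(O[Si](C(C)C)(C(C)C)C(C)C)c(OC)c2)ccc1O[Si](C(C)C)(C(C)C)C(C)C | intermediate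
15 | 2-{(2S,3R)-1-[3-methoxy-4-(triisopropylsilyloxy)phenyl]-4-[3,5-dimethoxy-4-(triisopropylsilyloxy)phenyl]-3-methylbutan-2-yl}-4,4,5,5-tetramethyl-1,3,2-dioxaborolane | COc1cc(C[C@H](B3OC(C)(C)C(C)(C)O3)[C@H](C)Cc2cc(OC)c(O[Si](C(C)C)(C(C)C)C(C)C)c(OC)c2)ccc1O[Si](C(C)C)(C(C)C)C(C)C | intermediate
16 | lithium (chloromethyl)boronate of 15 | [Li+].COc1cc(C[C@H]([B-]3(CCl)OC(C)(C)C(C)(C)O3)[C@H](C)Cc2cc(OC)c(O[Si](C(C)C)(C(C)C)C(C)C)c(OC)c2)ccc1O[Si](C(C)C)(C(C)C)C(C)C | intermediate
17 | 2-{(2S,3R)-4-[3,5-dimethoxy-4-(triisopropylsilyloxy)phenyl]-2-{[3-methoxy-4-(triisopropylsilyloxy)phenyl]methyl}-3-methylbutyl}-4,4,5,5-tetramethyl-1,3,2-dioxaborolane | COc1cc(C[C@H](CB3OC(C)(C)C(C)(C)O3)[C@H](C)Cc2cc(OC)c(O[Si](C(C)C)(C(C)C)C(C)C)c(OC)c2)ccc1O[Si](C(C)C)(C(C)C)C(C)C | intermediate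
18 | lithium phenylboronate of 17 | [Li+].COc1cc(C[C@H](C[B-]3(c4ccccc4)OC(C)(C)C(C)(C)O3)[C@H](C)Cc2cc(OC)c(O[Si](C(C)C)(C(C)C)C(C)C)c(OC)c2)ccc1O[Si](C(C)C)(C(C)C)C(C)C | intermediate
19 | primary alkyl radical at C9 formed from 18 | COc1cc(C[C@H]([CH2])[C@H](C)Cc2cc(OC)c(O[Si](C(C)C)(C(C)C)C(C)C)c(OC)c2)ccc1O[Si](C(C)C)(C(C)C)C(C)C | intermediate
20 | triisopropyl{4-[(2S,3R)-4-(3,5-dimethoxy-4-triisopropylsilyloxyphenyl)-2,3-dimethylbutyl]-2-methoxyphenoxy}silane | COc1cc(C[C@H](C)[C@H](C)Cc2cc(OC)c(O[Si](C(C)C)(C(C)C)C(C)C)c(OC)c2)ccc1O[Si](C(C)C)(C(C)C)C(C)C | intermediate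
21 | 4-[(2R,3S)-4-(4-hydroxy-3-methoxyphenyl)-2,3-dimethylbutyl]-2,6-dimethoxyphenol | COc1cc(C[C@H](C)[C@H](C)Cc2cc(OC)c(O)c(OC)c2)ccc1O | target

**Step count**

Total steps: 9. Longest linear sequence: 7 steps (steps 3, 4, 5, 6, 7, 8, 9, from compound 4).

**Steps most likely to fail**

1. Step 6. What may go wrong: deprotonation at the benzylic CH2 of 3 followed by loss of the benzoate instead of α-lithiation; slow or reversible boronate formation at the hindered secondary boron, which lets the carbenoid decay and lowers stereochemical fidelity; a sluggish 1,2-shift. Fallback, setting out from 12 and coming back at 20: the central bond is made with the small carbenoid 10 instead, and ring A is attached last. Compound 12 is homologated a second time with 10 (from 9, s-BuLi, (−)-sparteine, Et2O, −78 °C, then 35 °C), which should give 2-[(2R,3R)-4-(3,5-dimethoxy-4-triisopropylsilyloxyphenyl)-3-methylbutan-2-yl]-4,4,5,5-tetramethyl-1,3,2-dioxaborolane F1. Matteson CH2 insertion (BrCH2Cl, n-BuLi, THF, −78 °C to rt) should then give 2-[(2S,3R)-4-(3,5-dimethoxy-4-triisopropylsilyloxyphenyl)-2,3-dimethylbutyl]-4,4,5,5-tetramethyl-1,3,2-dioxaborolane F2. An sp3–sp2 Suzuki–Miyaura coupling (Pd(OAc)2, RuPhos, K3PO4, toluene/H2O, 90 °C) with (4-bromo-2-methoxyphenoxy)triisopropylsilane F3, prepared from commercial 4-bromo-2-methoxyphenol with TIPSCl and imidazole, should deliver 20. Any partial loss of silyl groups in the coupling is harmless because step 9 follows.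

2. Step 8. What may go wrong: inefficient single-electron oxidation of a primary alkyl boronate, quenching of the excited photocatalyst by the two electron-rich arenes, or addition of the primary radical to ring B before hydrogen-atom transfer. Fallback, setting out from 17 and coming back at 20: a polar C–O route replaces the radical C–B cleavage. Oxidation of 17 (NaBO3·4H2O, THF/H2O, rt) should give (2S,3R)-4-(3,5-dimethoxy-4-triisopropylsilyloxyphenyl)-2-[(3-methoxy-4-triisopropylsilyloxyphenyl)methyl]-3-methylbutan-1-ol F4. Tosylation (TsCl, Et3N, DMAP, CH2Cl2) should give the corresponding p-toluenesulfonate F5, and hydride displacement (LiBHEt3, THF, 0 °C to rt) should give 20.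

3. Step 7. What may go wrong: slow boronate formation at the hindered secondary boron while the short-lived chloromethyllithium decomposes, and competing attack of n-BuLi on boron. Fallback, setting out from 15 and coming back at 17: a longer-lived, preformed carbenoid and a hydride 1,2-shift are used instead. LiCHCl2 (from CH2Cl2 and n-BuLi, THF, −100 °C) is added to 15, followed by ZnCl2 and warming to rt, which should give 2-{(2S,3R)-1-chloro-4-(3,5-dimethoxy-4-triisopropylsilyloxyphenyl)-2-[(3-methoxy-4-triisopropylsilyloxyphenyl)methyl]-3-methylbutyl}-4,4,5,5-tetramethyl-1,3,2-dioxaborolane F6 as a mixture of epimers at the chlorinated carbon. Treatment with LiBHEt3 (THF, −78 °C to rt) adds hydride to boron and shifts it to carbon with loss of chloride, which removes that stereocenter and should give 17.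

**Further compounds**

F1 | step 6 | 2-[(2R,3R)-4-(3,5-dimethoxy-4-triisopropylsilyloxyphenyl)-3-methylbutan-2-yl]-4,4,5,5-tetramethyl-1,3,2-dioxaborolane | C[C@@H](B1OC(C)(C)C(C)(C)O1)[C@H](C)Cc1cc(OC)c(O[Si](C(C)C)(C(C)C)C(C)C)c(OC)c1
F2 | step 6 | 2-[(2S,3R)-4-(3,5-dimethoxy-4-triisopropylsilyloxyphenyl)-2,3-dimethylbutyl]-4,4,5,5-tetramethyl-1,3,2-dioxaborolane | C[C@@H](CB1OC(C)(C)C(C)(C)O1)[C@H](C)Cc1cc(OC)c(O[Si](C(C)C)(C(C)C)C(C)C)c(OC)c1
F3 | step 6 | (4-bromo-2-methoxyphenoxy)triisopropylsilane | COc1cc(Br)ccc1O[Si](C(C)C)(C(C)C)C(C)C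
F4 | step 8 | (2S,3R)-4-(3,5-dimethoxy-4-triisopropylsilyloxyphenyl)-2-[(3-methoxy-4-triisopropylsilyloxyphenyl)methyl]-3-methylbutan-1-ol | COc1cc(C[C@H](CO)[C@H](C)Cc2cc(OC)c(O[Si](C(C)C)(C(C)C)C(C)C)c(OC)c2)ccc1O[Si](C(C)C)(C(C)C)C(C)C
F5 | step 8 | (2S,3R)-4-(3,5-dimethoxy-4-triisopropylsilyloxyphenyl)-2-[(3-methoxy-4-triisopropylsilyloxyphenyl)methyl]-3-methylbutyl 4-methylbenzenesulfonate | COc1cc(C[C@H](COS(=O)(=O)c3ccc(C)cc3)[C@H](C)Cc2cc(OC)c(O[Si](C(C)C)(C(C)C)C(C)C)c(OC)c2)ccc1O[Si](C(C)C)(C(C)C)C(C)C
F6 | step 7 | 2-{(2S,3R)-1-chloro-4-(3,5-dimethoxy-4-triisopropylsilyloxyphenyl)-2-[(3-methoxy-4-triisopropylsilyloxyphenyl)methyl]-3-methylbutyl}-4,4,5,5-tetramethyl-1,3,2-dioxaborolane (epimers at C1) | COc1cc(C[C@H](C(Cl)B3OC(C)(C)C(C)(C)O3)[C@H](C)Cc2cc(OC)c(O[Si](C(C)C)(C(C)C)C(C)C)c(OC)c2)ccc1O[Si](C(C)C)(C(C)C)C(C)C
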